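The route rests on cutting the C2–C3 bond of the dihydrofuran ring in the inner 6-hydroxybenzofuran (unit B). C3 carries two aryl groups and C2 carries O1 and the 4-hydroxyphenyl group, so C3 can be a diaryl (donor/donor) dirhodium carbene and C2 the CH2 of an aryl 4-methoxybenzyl ether. One catalyst-controlled 1,5 C–H insertion then closes the ring, makes the C–C bond and sets C3; acid equilibration at C2 gives the trans pair. The precursor is an open benzophenone hydrazone with a bromine handle at C4, from which the formyl-bearing unit A is built by a second insertion of the same kind.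

Key step: step 5

Locants: unit A is the 2,3-dihydrobenzofuran carrying the formyl group at C5; unit B is the 2,3-dihydrobenzofuran carrying the hydroxyl at C6, joined through its C4 to C3 of unit A. The target is (2R,3R) in both units, each ring trans.

Assumption: Rh2(R-PTAD)4 (PTAD = (1-adamantyl)(phthalimido)acetate) is taken as the catalyst enantiomer that delivers the 3R centres. The sense is assigned by analogy; should a test run show the opposite sense, Rh2(S-PTAD)4 is used in steps 5 and 8 with no other change.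

Step 1
Reactants: 1 1-bromo-3,5-dimethoxybenzene; 2 3,5-dimethoxybenzoyl chloride
Product: 3 (2-bromo-4,6-dimethoxyphenyl)(3,5-dimethoxyphenyl)methanone
Conditions: AlCl3 (1.2 equiv), CH2Cl2, 0 °C → rt
Reagents that add atoms: none
Why: Friedel–Crafts acylation should occur at C2 of 1, which is para to one methoxy group and ortho to the other and less crowded than C4 between the two methoxy groups, and the ketone formed deactivates the ring against a second acylation.

Step 2
Reactants: 3 (2-bromo-4,6-dimethoxyphenyl)(3,5-dimethoxyphenyl)methanone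
Product: 4 (2-bromo-6-hydroxy-4-methoxyphenyl)(3,5-dimethoxyphenyl)methanone
Conditions: BCl3 (1.2 equiv), CH2Cl2, −78 → 0 °C; H2O
Reagents that add atoms: none
Why: Chelation-directed demethylation, in which BCl3 bridges the ketone oxygen and the ortho methoxy oxygen in a six-membered chelate so that chloride should cleave only that methyl ether and leave the other three untouched.

Step 3
Reactants: 4 (2-bromo-6-hydroxy-4-methoxyphenyl)(3,5-dimethoxyphenyl)methanone; 5 4-methoxybenzyl chloride
Product: 6 {2-bromo-4-methoxy-6-[(4-methoxybenzyl)oxy]phenyl}(3,5-dimethoxyphenyl)methanone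
Conditions: K2CO3, n-Bu4NI (cat.), DMF, 60 °C
Reagents that add atoms: none
Why: Williamson ether synthesis on the only free phenol installs the benzylic CH2 that later becomes C2 of unit B together with its 4-methoxyphenyl group.

Step 4
Reactants: 6 {2-bromo-4-methoxy-6-[(4-methoxybenzyl)oxy]phenyl}(3,5-dimethoxyphenyl)methanone
Product: 7 hydrazone of 6 (E/Z mixture)
Conditions: N2H4·H2O (20 equiv), AcOH (1 equiv), n-BuOH, 110 °C, sealed tube
Reagents that add atoms: hydrazine (NN)
Why: Hydrazone condensation, for which the small and strongly nucleophilic hydrazine under forcing, mildly acidic conditions should overcome the shielding of the carbonyl by the two ortho substituents while the aryl bromide and the ethers are inert.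

Step 5
Reactants: 7 hydrazone of 6
Product: 10 (2R,3R)-4-bromo-3-(3,5-dimethoxyphenyl)-6-methoxy-2-(4-methoxyphenyl)-2,3-dihydrobenzofuran, via diazo compound 8 (not isolated), via cis-dihydrobenzofuran 9 (not isolated)
Conditions: MnO2 (10 equiv), CH2Cl2, rt, filter; slow addition to Rh2(R-PTAD)4 (1 mol %), CH2Cl2, 0 °C → rt; then CF3CO2H (10 equiv), rt
Reagents that add atoms: none
Why: MnO2 dehydrogenates the hydrazone to the diaryldiazomethane 8, the dirhodium tetracarboxylate expels N2 to give a donor/donor rhodium carbene at the future C3, and this carbene inserts through a concerted, asynchronous three-centre (hydride-shift-like) transition state into one C–H bond of the ArO–CH2–Ar group, which forms the C3–C2 bond. The closest known reaction type is the enantioselective intramolecular C–H insertion of donor/donor dirhodium carbenes into aryl benzyl ethers to give 2,3-diaryl-2,3-dihydrobenzofurans. The five-membered ring O1–C2–C3–C3a–C7a is closed by 1,5 C–H insertion, the carbene carbon joining the carbon five atoms away. C3 is set by the chiral phthalimido carboxylate ligands, which select one enantiotopic methylene hydrogen and one carbene face; C2 is first cis to C3 because the insertion is concerted, and trifluoroacetic acid then ionises the C2–O1 bond reversibly (4-methoxybenzylic cation) so that C2 settles trans under control of C3, which cannot epimerise. The step needs site selectivity and suppression of azine or carbene-dimer formation: the ether CH2 is the only C–H in a 1,5 relation to the carbene and is activated by both the oxygen and the electron-rich arene, the ortho bromine is inert to the weakly electrophilic donor/donor carbene, and the diazo compound is added slowly to the catalyst.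

Step 6
Reactants: 11 5-bromo-2-hydroxybenzonitrile; 5 4-methoxybenzyl chloride
Product: 12 5-bromo-2-[(4-methoxybenzyl)oxy]benzonitrile
Conditions: K2CO3, DMF, 60 °C
Reagents that add atoms: none
Why: Williamson ether synthesis on an acidic cyanophenol gives the unit A building block, which already carries the CH2 for C2 of unit A and the bromine that later becomes the formyl group.

Step 7
Reactants: 10 (2R,3R)-4-bromo-3-(3,5-dimethoxyphenyl)-6-methoxy-2-(4-methoxyphenyl)-2,3-dihydrobenzofuran; 12 5-bromo-2-[(4-methoxybenzyl)oxy]benzonitrile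
Product: 15 hydrazone of {5-bromo-2-[(4-methoxybenzyl)oxy]phenyl}[(2R,3R)-3-(3,5-dimethoxyphenyl)-6-methoxy-2-(4-methoxyphenyl)-2,3-dihydrobenzofuran-4-yl]methanone (E/Z mixture), via aryllithium 13 (not isolated), via ketimine 14 (not isolated)
Conditions: t-BuLi (2.1 equiv), THF, −78 °C; cannulate into 12 (1.1 equiv), THF, −78 → 0 °C; then AcOH (3 equiv), N2H4·H2O (10 equiv), EtOH, 60 °C
Reagents that add atoms: hydrazine (NN)
Why: Bromine–lithium exchange at −78 °C should outrun deprotonation, the aryllithium adds once to the nitrile to give an N-lithio ketimine, and the protonated N–H ketimine undergoes transimination with hydrazine far more readily than a doubly ortho-substituted ketone would condense, with the two stereocentres of unit B untouched.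

Step 8
Reactants: 15 hydrazone from step 7
Product: 18 (2R,3R)-5-bromo-3-[(2R,3R)-3-(3,5-dimethoxyphenyl)-6-methoxy-2-(4-methoxyphenyl)-2,3-dihydrobenzofuran-4-yl]-2-(4-methoxyphenyl)-2,3-dihydrobenzofuran, via diazo compound 16 (not isolated), via cis ring A bromide 17 (not isolated)
Conditions: MnO2 (10 equiv), CH2Cl2, rt, filter; slow addition to Rh2(R-PTAD)4 (2 mol %), CH2Cl2, 0 °C → rt; then CF3CO2H (10 equiv), rt
Reagents that add atoms: none
Why: The same donor/donor carbene 1,5 C–H insertion closes the dihydrofuran ring of unit A, with C3 set by the same catalyst enantiomer (same spatial sense as in step 5, catalyst control relied upon over the resident centres), C2 equilibrated from cis to trans by the acid, and no competition from the C–H bonds of unit B, whose insertion would need a four-membered or a strained peri-fused ring.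

Step 9
Reactants: 18 bis(dihydrobenzofuran) bromide from step 8
Product: 20 (2R,3R)-3-[(2R,3R)-3-(3,5-dimethoxyphenyl)-6-methoxy-2-(4-methoxyphenyl)-2,3-dihydrobenzofuran-4-yl]-2-(4-methoxyphenyl)-2,3-dihydrobenzofuran-5-carbaldehyde, via aryllithium 19 (not isolated)
Conditions: t-BuLi (2.1 equiv), THF, −78 °C; DMF (5 equiv), −78 → 0 °C; 1 M HCl
Reagents that add atoms: N,N-dimethylformamide (CN(C)C=O)
Why: Bromine–lithium exchange followed by formylation of the aryllithium with DMF (Bouveault aldehyde synthesis) should be faster at −78 °C than any deprotonation at the benzylic positions, so all four stereocentres are kept.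

Step 10
Reactants: 20 pentamethyl ether aldehyde from step 9
Product: 21 (2R,3R)-3-[(2R,3R)-3-(3,5-dihydroxyphenyl)-6-hydroxy-2-(4-hydroxyphenyl)-2,3-dihydrobenzofuran-4-yl]-2-(4-hydroxyphenyl)-2,3-dihydrobenzofuran-5-carbaldehyde
Conditions: BBr3 (12 equiv), CH2Cl2, −78 °C → rt; MeOH, H2O, 0 °C
Reagents that add atoms: none
Why: Lewis-acid cleavage of the five aryl methyl ethers by BBr3 should leave the aryl aldehyde intact (released from its boron complex on hydrolysis), and any reversible ionisation at C2 of either ring returns to the trans arrangement already in place because the C3 centres cannot epimerise.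

Compound list
1 | 1-bromo-3,5-dimethoxybenzene | COc1cc(Br)cc(OC)c1 | starting material
2 | 3,5-dimethoxybenzoyl chloride | COc1cc(cc(OC)c1)C(=O)Cl | starting material
3 | (2-bromo-4,6-dimethoxyphenyl)(3,5-dimethoxyphenyl)methanone | COc1cc(OC)c(C(=O)c2cc(OC)cc(OC)c2)c(Br)c1 | intermediate
4 | (2-bromo-6-hydroxy-4-methoxyphenyl)(3,5-dimethoxyphenyl)methanone | COc1cc(O)c(C(=O)c2cc(OC)cc(OC)c2)c(Br)c1 | intermediate
5 | 4-methoxybenzyl chloride | COc1ccc(CCl)cc1 | starting material
6 | {2-bromo-4-methoxy-6-[(4-methoxybenzyl)oxy]phenyl}(3,5-dimethoxyphenyl)methanone | COc1ccc(COc2cc(OC)cc(Br)c2C(=O)c2cc(OC)cc(OC)c2)cc1 | intermediate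
7 | hydrazone of 6 (E/Z mixture) | COc1ccc(COc2cc(OC)cc(Br)c2C(=NN)c2cc(OC)cc(OC)c2)cc1 | intermediate
8 | 1-bromo-2-[diazo(3,5-dimethoxyphenyl)methyl]-5-methoxy-3-[(4-methoxybenzyl)oxy]benzene (not isolated) | COc1ccc(COc2cc(OC)cc(Br)c2C(=[N+]=[N-])c2cc(OC)cc(OC)c2)cc1 | intermediate
9 | (2S,3R)-4-bromo-3-(3,5-dimethoxyphenyl)-6-methoxy-2-(4-methoxyphenyl)-2,3-dihydrobenzofuran, cis (not isolated) | Brc1cc(OC)cc2c1[C@@H](c1cc(OC)cc(OC)c1)[C@@H](c1ccc(OC)cc1)O2 | intermediate
10 | (2R,3R)-4-bromo-3-(3,5-dimethoxyphenyl)-6-methoxy-2-(4-methoxyphenyl)-2,3-dihydrobenzofuran, trans | Brc1cc(OC)cc2c1[C@@H](c1cc(OC)cc(OC)c1)[C@H](c1ccc(OC)cc1)O2 | intermediate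
11 | 5-bromo-2-hydroxybenzonitrile | N#Cc1cc(Br)ccc1O | starting material
12 | 5-bromo-2-[(4-methoxybenzyl)oxy]benzonitrile | COc1ccc(COc2ccc(Br)cc2C#N)cc1 | intermediate
13 | [(2R,3R)-3-(3,5-dimethoxyphenyl)-6-methoxy-2-(4-methoxyphenyl)-2,3-dihydrobenzofuran-4-yl]lithium (not isolated) | [Li]c1cc(OC)cc2c1[C@@H](c1cc(OC)cc(OC)c1)[C@H](c1ccc(OC)cc1)O2 | intermediate
14 | N–H ketimine from 13 and 12, formed from its N-lithio salt on protonation (not isolated) | N=C(c1cc(Br)ccc1OCc1ccc(OC)cc1)c1cc(OC)cc2c1[C@@H](c1cc(OC)cc(OC)c1)[C@H](c1ccc(OC)cc1)O2 | intermediate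
15 | hydrazone of {5-bromo-2-[(4-methoxybenzyl)oxy]phenyl}[(2R,3R)-3-(3,5-dimethoxyphenyl)-6-methoxy-2-(4-methoxyphenyl)-2,3-dihydrobenzofuran-4-yl]methanone (E/Z mixture) | NN=C(c1cc(Br)ccc1OCc1ccc(OC)cc1)c1cc(OC)cc2c1[C@@H](c1cc(OC)cc(OC)c1)[C@H](c1ccc(OC)cc1)O2 | intermediate
16 | diazo compound from 15 (not isolated) | [N-]=[N+]=C(c1cc(Br)ccc1OCc1ccc(OC)cc1)c1cc(OC)cc2c1[C@@H](c1cc(OC)cc(OC)c1)[C@H](c1ccc(OC)cc1)O2 | intermediate
17 | (2S,3R)-5-bromo-3-[(2R,3R)-3-(3,5-dimethoxyphenyl)-6-methoxy-2-(4-methoxyphenyl)-2,3-dihydrobenzofuran-4-yl]-2-(4-methoxyphenyl)-2,3-dihydrobenzofuran, ring A cis (not isolated) | Brc1ccc2c(c1)[C@@H](c1cc(OC)cc3c1[C@@H](c1cc(OC)cc(OC)c1)[C@H](c1ccc(OC)cc1)O3)[C@@H](c1ccc(OC)cc1)O2 | intermediate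
18 | (2R,3R)-5-bromo-3-[(2R,3R)-3-(3,5-dimethoxyphenyl)-6-methoxy-2-(4-methoxyphenyl)-2,3-dihydrobenzofuran-4-yl]-2-(4-methoxyphenyl)-2,3-dihydrobenzofuran | Brc1ccc2c(c1)[C@@H](c1cc(OC)cc3c1[C@@H](c1cc(OC)cc(OC)c1)[C@H](c1ccc(OC)cc1)O3)[C@H](c1ccc(OC)cc1)O2 | intermediate
19 | aryllithium from 18, lithium at C5 of unit A (not isolated) | [Li]c1ccc2c(c1)[C@@H](c1cc(OC)cc3c1[C@@H](c1cc(OC)cc(OC)c1)[C@H](c1ccc(OC)cc1)O3)[C@H](c1ccc(OC)cc1)O2 | intermediate
20 | (2R,3R)-3-[(2R,3R)-3-(3,5-dimethoxyphenyl)-6-methoxy-2-(4-methoxyphenyl)-2,3-dihydrobenzofuran-4-yl]-2-(4-methoxyphenyl)-2,3-dihydrobenzofuran-5-carbaldehyde | O=Cc1ccc2c(c1)[C@@H](c1cc(OC)cc3c1[C@@H](c1cc(OC)cc(OC)c1)[C@H](c1ccc(OC)cc1)O3)[C@H](c1ccc(OC)cc1)O2 | intermediate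
21 | (2R,3R)-3-[(2R,3R)-3-(3,5-dihydroxyphenyl)-6-hydroxy-2-(4-hydroxyphenyl)-2,3-dihydrobenzofuran-4-yl]-2-(4-hydroxyphenyl)-2,3-dihydrobenzofuran-5-carbaldehyde | O=Cc1ccc2c(c1)[C@@H](c1cc(O)cc3c1[C@@H](c1cc(O)cc(O)c1)[C@H](c1ccc(O)cc1)O3)[C@H](c1ccc(O)cc1)O2 | target

Total step count: 10
Longest linear sequence: 9 steps (steps 1 to 5 and 7 to 10; step 6 is a one-step side branch)

Steps most likely to fail

The two carbene insertions (steps 5 and 8) are ranked below the following three because their reaction type is established for aryl benzyl ethers of this kind.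

1. Step 4. The condensation may stall because the carbonyl carbon is shielded on both faces by the ortho bromine and the ortho benzyloxy group; prolonged heating may let the hydrazone nitrogen attack the carbon bearing bromine. Fallback, setting out from 6 and coming back at 7: the ketone is thionated with 2,4-bis(4-methoxyphenyl)-1,3,2,4-dithiadiphosphetane 2,4-disulfide (0.6 equiv, toluene, 110 °C) to the thioketone F1, whose far more reactive C=S group should exchange with N2H4·H2O in EtOH at rt, with loss of hydrogen sulfide, to give 7.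

2. Step 7. Bromine–lithium scrambling between aryllithium 13 and the aryl bromide of nitrile 12 may compete with addition to the nitrile; slow addition of the hindered aryllithium may also allow proton transfer from a benzylic position followed by ring opening. Fallback, setting out from 10 and coming back at 15: 5-bromo-2-hydroxybenzaldehyde is alkylated with 5 (K2CO3, DMF) to 5-bromo-2-[(4-methoxybenzyl)oxy]benzaldehyde F2. Aryllithium 13, made from 10 as in step 7, adds to F2 at −78 °C, where carbonyl addition is faster than any exchange, to give the diaryl carbinol F3 as a mixture of carbinol epimers. MnO2 in CH2Cl2 oxidises F3 to the diaryl ketone F4, and condensation with N2H4·H2O (AcOH, n-BuOH, 110 °C) gives 15.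

3. Step 10. During the exhaustive ether cleavage, the Lewis-acid-complexed aldehyde may attack the electron-rich rings, and the dihydrofuran rings may open at C2 with capture of the benzylic cation by bromide or by an arene. Fallback, setting out from 18 and coming back at 21: the ethers are cleaved before the aldehyde exists and the phenols are carried as silyl ethers. BBr3 (CH2Cl2, −78 °C → rt) converts 18 into the pentaphenol bromide F5; TBSCl and imidazole in DMF give the pentakis(tert-butyldimethylsilyl) ether F6; t-BuLi then DMF (THF, −78 °C) gives the silylated aldehyde F7; HF·pyridine in THF at 0 °C releases 21.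

Further compounds
F1 | step 4 | {2-bromo-4-methoxy-6-[(4-methoxybenzyl)oxy]phenyl}(3,5-dimethoxyphenyl)methanethione | COc1ccc(COc2cc(OC)cc(Br)c2C(=S)c2cc(OC)cc(OC)c2)cc1
F2 | step 7 | 5-bromo-2-[(4-methoxybenzyl)oxy]benzaldehyde | COc1ccc(COc2ccc(Br)cc2C=O)cc1
F3 | step 7 | {5-bromo-2-[(4-methoxybenzyl)oxy]phenyl}[(2R,3R)-3-(3,5-dimethoxyphenyl)-6-methoxy-2-(4-methoxyphenyl)-2,3-dihydrobenzofuran-4-yl]methanol (carbinol epimers) | OC(c1cc(Br)ccc1OCc1ccc(OC)cc1)c1cc(OC)cc2c1[C@@H](c1cc(OC)cc(OC)c1)[C@H](c1ccc(OC)cc1)O2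
F4 | step 7 | {5-bromo-2-[(4-methoxybenzyl)oxy]phenyl}[(2R,3R)-3-(3,5-dimethoxyphenyl)-6-methoxy-2-(4-methoxyphenyl)-2,3-dihydrobenzofuran-4-yl]methanone | O=C(c1cc(Br)ccc1OCc1ccc(OC)cc1)c1cc(OC)cc2c1[C@@H](c1cc(OC)cc(OC)c1)[C@H](c1ccc(OC)cc1)O2
F5 | step 10 | (2R,3R)-4-[(2R,3R)-5-bromo-2-(4-hydroxyphenyl)-2,3-dihydrobenzofuran-3-yl]-3-(3,5-dihydroxyphenyl)-2-(4-hydroxyphenyl)-2,3-dihydrobenzofuran-6-ol | Brc1ccc2c(c1)[C@@H](c1cc(O)cc3c1[C@@H](c1cc(O)cc(O)c1)[C@H](c1ccc(O)cc1)O3)[C@H](c1ccc(O)cc1)O2
F6 | step 10 | pentakis(tert-butyldimethylsilyl) ether of F5 | Brc1ccc2c(c1)[C@@H](c1cc(O[Si](C)(C)C(C)(C)C)cc3c1[C@@H](c1cc(O[Si](C)(C)C(C)(C)C)cc(O[Si](C)(C)C(C)(C)C)c1)[C@H](c1ccc(O[Si](C)(C)C(C)(C)C)cc1)O3)[C@H](c1ccc(O[Si](C)(C)C(C)(C)C)cc1)O2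
F7 | step 10 | pentakis(tert-butyldimethylsilyl) ether of 21 | O=Cc1ccc2c(c1)[C@@H](c1cc(O[Si](C)(C)C(C)(C)C)cc3c1[C@@H](c1cc(O[Si](C)(C)C(C)(C)C)cc(O[Si](C)(C)C(C)(C)C)c1)[C@H](c1ccc(O[Si](C)(C)C(C)(C)C)cc1)O3)[C@H](c1ccc(O[Si](C)(C)C(C)(C)C)cc1)O2
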